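The target is disconnected at both C4–O bonds of the central C4–O–C4' ether. If the methyl on O5' is set aside, the molecule is C2-symmetric, and in each flavan half the C5 hydroxyl of ring A is ortho to the benzylic C4 of ring C, so C4 can ionise to an o-quinone methide (C5=O, C4a=C4). A mild acid therefore condenses two molecules of (2S,4S)-5-hydroxy-6,7-dimethoxyflavan-4-ol, a single monomer made from a chiral-pool (S)-flavanone, into the bis-phenolic ether, creating both ether bonds and the C4 and C4' stereocentres in one operation; one statistical O-methylation then breaks the symmetry.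

Key step: step 6

Assumption: salts and chelates that exist only until aqueous work-up (the lithium carboxylate in step 2, the boron chelate in step 4, the borate esters in step 5) are treated as forms of the product and are not numbered separately.

Step 1
Reactants: 1 3,4,5-trimethoxyphenol; 2 ethyl (R)-3-hydroxy-3-phenylpropanoate
Product: 3 ethyl (S)-3-phenyl-3-(3,4,5-trimethoxyphenoxy)propanoate
Conditions: PPh3, DIAD (slow addition), toluene, 0 °C → rt
Reagents that add atoms: none
Why: Mitsunobu etherification, in which the phenol (acidic enough to protonate the betaine) displaces the benzylic oxyphosphonium group by SN2, so the R carbinol centre is inverted to the S aryl ether that later becomes C2, while low temperature and slow azodicarboxylate addition hold back elimination to ethyl cinnamate.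

Step 2
Reactants: 3 ethyl (S)-3-phenyl-3-(3,4,5-trimethoxyphenoxy)propanoate
Product: 4 (S)-3-phenyl-3-(3,4,5-trimethoxyphenoxy)propanoic acid
Conditions: LiOH·H2O, THF/H2O (3:1), 0 °C → rt; then 1 M HCl, 0 °C
Reagents that add atoms: lithium hydroxide (its oxygen ends in the CO2H group), [Li+].[OH-]
Why: Ester saponification by acyl–oxygen cleavage, which at 0 °C should be much faster than α-deprotonation, so E1cB loss of the aryloxide is not expected and the benzylic stereocentre, which carries no acidic hydrogen, stays untouched.

Step 3
Reactants: 4 (S)-3-phenyl-3-(3,4,5-trimethoxyphenoxy)propanoic acid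
Product: 6 (2S)-5,6,7-trimethoxyflavanone, via mixed trifluoroacetic anhydride 5 (not isolated)
Conditions: (CF3CO)2O (1.2 equiv), CH2Cl2, 0 °C → rt
Reagents that add atoms: none
Why: Intramolecular Friedel–Crafts acylation through the mixed anhydride, in which the carbon ortho to the ether oxygen is activated by three oxygen donors and the two ortho positions are equivalent by symmetry, so a single chromanone (ring C closed onto ring A, methoxy groups at C5, C6 and C7) should form without any bond to C2 being broken.

Step 4
Reactants: 6 (2S)-5,6,7-trimethoxyflavanone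
Product: 7 (2S)-5-hydroxy-6,7-dimethoxyflavanone
Conditions: BCl3 (1.2 equiv), CH2Cl2, −78 → 0 °C; then H2O
Reagents that add atoms: none
Why: Chelation-directed aryl methyl ether cleavage, in which BCl3 is held between the C4 carbonyl oxygen and the peri 5-methoxy oxygen so that chloride removes only that methyl group, the standard selective 5-O-demethylation of polymethoxylated flavonoids.

Step 5
Reactants: 7 (2S)-5-hydroxy-6,7-dimethoxyflavanone
Product: 8 (2S,4S)-5-hydroxy-6,7-dimethoxyflavan-4-ol
Conditions: NaBH4 (excess), THF/MeOH (4:1), 0 °C → rt; pH 7 phosphate buffer, no chromatography on untreated silica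
Reagents that add atoms: none
Why: Borohydride reduction of the aryl ketone, with axial hydride delivery on the half-chair that carries an equatorial 2-phenyl group giving the equatorial 4-hydroxyl (2,4-cis, 4S), and neutral work-up sparing the acid-labile o-hydroxybenzyl alcohol, which is taken directly into step 6.

Step 6
Reactants: 8 (2S,4S)-5-hydroxy-6,7-dimethoxyflavan-4-ol (two molecules)
Product: 11 bis[(2S,4R)-5-hydroxy-6,7-dimethoxyflavan-4-yl] ether, via o-quinone methide 9 (not isolated), via trans-flavan-4-ol 10 (not isolated)
Conditions: PPTS (5 mol%), CH2Cl2 (0.5 M), rt; then powdered 4 Å molecular sieves, rt; Et3N quench, chromatography on Et3N-deactivated silica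
Reagents that add atoms: none
Why: PPTS protonates the benzylic 4-OH of 8 while the C5 hydroxyl of ring A gives up its proton, so water leaves and the o-quinone methide 9 (C5=O, C4a=C4) forms; before the sieves are added the liberated water re-adds to 9 and relays cis-8 to the trans alcohol 10, and once water is sequestered the 4-OH of 10 adds across C4 and O5 of a further molecule of 9 with rearomatisation of ring A, so that each of the two C4–O bonds of 11 arises from capture of 9 by oxygen. The closest known reaction type is the acid- or heat-induced dehydrative etherification of o-hydroxybenzyl alcohols by way of o-quinone methides, including their self-condensation to bis(2-hydroxybenzyl) ethers; no ring is closed. C4 and C4' are both set under control of the existing C2 and C2' centres: the oxygen nucleophile enters the half-chair of 9 along the pseudoaxial line, on the face opposite the equatorial 2-phenyl group, which gives the 2,4-trans (4R) arrangement, and a pseudoequatorial C4–O bond would in addition suffer peri strain with the C5–OH. Because every C4–O bond next to a free C5–OH stays ionisable, any ether first formed from unepimerised cis-8 re-enters the same manifold and should be corrected to the trans,trans isomer, which is why the C4 configuration of 8 does not matter. The selectivity needed is O- over C-capture (C8 of ring A is a potential arene nucleophile) and avoidance of proton loss from C3: the weak acid, the weakly polar medium and the high concentration favour the reversible, hydrogen-bond-assisted O–H addition, C8 is shielded by O1 and the 7-methoxy group, and the E geometry of C4a=C4 enforced by ring C holds the C3 hydrogens away from O5, which blocks the 1,5-hydrogen shift by which open-chain o-quinone methides collapse to vinylphenols. Cross-selectivity is not an issue, since electrophile and nucleophile derive from the same monomer.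

Step 7
Reactants: 11 bis[(2S,4R)-5-hydroxy-6,7-dimethoxyflavan-4-yl] ether
Product: 12 beilschmieflavonoid B, (2S,4R)-6,7-dimethoxy-4-{[(2S,4R)-5,6,7-trimethoxyflavan-4-yl]oxy}flavan-5-ol
Conditions: CH3I (1.0 equiv), K2CO3, DMF, 0 °C → rt
Reagents that add atoms: iodomethane, CI
Why: Williamson O-methylation of a phenol, in which the two phenols of 11 are exchanged by the C2 axis so that methylation of either gives the same compound 12, with limiting CH3I expected to give a statistical mixture from which unreacted 11 is recovered and recycled, and with the low temperature chosen so that the phenoxide does not expel the benzylic ether.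

Compound list
1 | 3,4,5-trimethoxyphenol | COc1cc(O)cc(OC)c1OC | starting material
2 | ethyl (R)-3-hydroxy-3-phenylpropanoate | CCOC(=O)C[C@@H](O)c1ccccc1 | starting material
3 | ethyl (S)-3-phenyl-3-(3,4,5-trimethoxyphenoxy)propanoate | CCOC(=O)C[C@H](Oc1cc(OC)c(OC)c(OC)c1)c1ccccc1 | intermediate
4 | (S)-3-phenyl-3-(3,4,5-trimethoxyphenoxy)propanoic acid | OC(=O)C[C@H](Oc1cc(OC)c(OC)c(OC)c1)c1ccccc1 | intermediate
5 | (S)-3-phenyl-3-(3,4,5-trimethoxyphenoxy)propanoic trifluoroacetic anhydride | FC(F)(F)C(=O)OC(=O)C[C@H](Oc1cc(OC)c(OC)c(OC)c1)c1ccccc1 | intermediate (not isolated)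
6 | (2S)-5,6,7-trimethoxyflavanone | COc1cc2c(c(OC)c1OC)C(=O)C[C@@H](c1ccccc1)O2 | intermediate
7 | (2S)-5-hydroxy-6,7-dimethoxyflavanone | COc1cc2c(c(O)c1OC)C(=O)C[C@@H](c1ccccc1)O2 | intermediate
8 | (2S,4S)-5-hydroxy-6,7-dimethoxyflavan-4-ol (2,4-cis) | COc1cc2c(c(O)c1OC)[C@@H](O)C[C@@H](c1ccccc1)O2 | intermediate
9 | (2S)-6,7-dimethoxy-2-phenyl-2,3-dihydro-5H-chromen-5-one (o-quinone methide) | COC1=C(OC)C(=O)C2=CC[C@@H](c3ccccc3)OC2=C1 | intermediate (not isolated)
10 | (2S,4R)-5-hydroxy-6,7-dimethoxyflavan-4-ol (2,4-trans) | COc1cc2c(c(O)c1OC)[C@H](O)C[C@@H](c1ccccc1)O2 | intermediate (not isolated)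
11 | bis[(2S,4R)-5-hydroxy-6,7-dimethoxyflavan-4-yl] ether | COc1cc2c(c(O)c1OC)[C@H](O[C@@H]1C[C@@H](c3ccccc3)Oc3cc(OC)c(OC)c(O)c31)C[C@@H](c1ccccc1)O2 | intermediate
12 | beilschmieflavonoid B | COc1cc2c(c(O)c1OC)[C@H](O[C@@H]1C[C@@H](c3ccccc3)Oc3cc(OC)c(OC)c(OC)c31)C[C@@H](c1ccccc1)O2 | target

Total step count: 7
Longest linear sequence: 7 steps (from 1 or 2 to 12)

Steps most likely to fail

1. Step 6. The o-quinone methide may be captured at carbon (C8 of ring A) instead of at oxygen, which would lead irreversibly to C4–C8 linked oligomers. Proton loss from C3 to a flav-3-ene and incomplete correction of cis-linked ether are further possibilities. Fallback (blocking group): setting out from 7, NBS (1.0 equiv, MeCN, 0 °C) should brominate C8, the only unsubstituted position of ring A, to give (2S)-8-bromo-5-hydroxy-6,7-dimethoxyflavanone F1. NaBH4 as in step 5 gives (2S,4S)-8-bromo-5-hydroxy-6,7-dimethoxyflavan-4-ol F2. The condensation of step 6, in which a C4–C8 bond can no longer form, gives bis[(2S,4R)-8-bromo-5-hydroxy-6,7-dimethoxyflavan-4-yl] ether F3. Bromine–lithium exchange (t-BuLi in excess to cover both phenols, THF, −78 °C, then MeOH) replaces both bromines by hydrogen, and the route is rejoined at 11.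

2. Step 7. The second, symmetry-equivalent phenol is methylated about as readily as the first, so over-methylation and incomplete conversion limit throughput. The phenoxide next to the benzylic ether may also trigger fragmentation. Fallback (no desymmetrisation): setting out from 6 and 8, NaBH4 reduction of 6 gives (2S,4S)-5,6,7-trimethoxyflavan-4-ol F4. Mitsunobu inversion with 4-nitrobenzoic acid (PPh3, DIAD, THF) gives (2S,4R)-5,6,7-trimethoxyflavan-4-yl 4-nitrobenzoate F5, and K2CO3/MeOH gives (2S,4R)-5,6,7-trimethoxyflavan-4-ol F6, which has no free C5–OH and cannot form an o-quinone methide. Slow addition of 8 to an excess of F6 under the catalyst of step 6 lets 9 be captured axially by the 4-OH of F6; excess F6 is recovered, and the route is rejoined directly at 12.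

3. Step 1. The β-hydroxy ester may eliminate to ethyl cinnamate, or the displacement may take on SN1 character with partial loss of configurational purity. Fallback (racemic synthesis and resolution, which bypasses steps 1 to 3): setting out from 1, acetylation (AcOH, BF3·OEt2, 85 °C) gives 1-(6-hydroxy-2,3,4-trimethoxyphenyl)ethan-1-one F7. Claisen–Schmidt condensation with benzaldehyde (KOH, EtOH, rt) gives (E)-1-(6-hydroxy-2,3,4-trimethoxyphenyl)-3-phenylprop-2-en-1-one F8, and oxa-Michael ring closure (NaOAc, EtOH, reflux) gives racemic 5,6,7-trimethoxyflavanone F9. Preparative chromatography on a chiral stationary phase separates the S enantiomer, at which the route is rejoined at 6, from (2R)-5,6,7-trimethoxyflavanone F10, which is returned to F9 by base-mediated ring opening and closure and resolved again.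

Further compounds
F1 | step 6 | (2S)-8-bromo-5-hydroxy-6,7-dimethoxyflavanone | COc1c(Br)c2c(c(O)c1OC)C(=O)C[C@@H](c1ccccc1)O2
F2 | step 6 | (2S,4S)-8-bromo-5-hydroxy-6,7-dimethoxyflavan-4-ol | COc1c(Br)c2c(c(O)c1OC)[C@@H](O)C[C@@H](c1ccccc1)O2
F3 | step 6 | bis[(2S,4R)-8-bromo-5-hydroxy-6,7-dimethoxyflavan-4-yl] ether | COc1c(Br)c2c(c(O)c1OC)[C@H](O[C@@H]1C[C@@H](c3ccccc3)Oc3c(Br)c(OC)c(OC)c(O)c31)C[C@@H](c1ccccc1)O2
F4 | step 7 | (2S,4S)-5,6,7-trimethoxyflavan-4-ol | COc1cc2c(c(OC)c1OC)[C@@H](O)C[C@@H](c1ccccc1)O2
F5 | step 7 | (2S,4R)-5,6,7-trimethoxyflavan-4-yl 4-nitrobenzoate | COc1cc2c(c(OC)c1OC)[C@H](OC(=O)c1ccc(cc1)[N+](=O)[O-])C[C@@H](c1ccccc1)O2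
F6 | step 7 | (2S,4R)-5,6,7-trimethoxyflavan-4-ol | COc1cc2c(c(OC)c1OC)[C@H](O)C[C@@H](c1ccccc1)O2
F7 | step 1 | 1-(6-hydroxy-2,3,4-trimethoxyphenyl)ethan-1-one | CC(=O)c1c(O)cc(OC)c(OC)c1OC
F8 | step 1 | (E)-1-(6-hydroxy-2,3,4-trimethoxyphenyl)-3-phenylprop-2-en-1-one | O=C(/C=C/c1ccccc1)c1c(O)cc(OC)c(OC)c1OC
F9 | step 1 | racemic 5,6,7-trimethoxyflavanone | COc1cc2c(c(OC)c1OC)C(=O)CC(c1ccccc1)O2
F10 | step 1 | (2R)-5,6,7-trimethoxyflavanone | COc1cc2c(c(OC)c1OC)C(=O)C[C@H](c1ccccc1)O2
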